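**Assumptions:**
- The target has no stereocentres, so "single enantiomer" is moot. The only stereochemical element is the E-enone, which is set in Step 6.
- Compounds are numbered in order of first appearance in the forward route, with the target last.
- Step 1 is assumed to alkylate the less hindered, more acidic OH (C1) of 3-methoxycatechol, the one remote from the OMe.

## Retrosynthetic overview
- The target is deprotected from the triacetate of the chalcone, which comes from an E-selective Mizoroki–Heck coupling of an aryl iodide with an aryl vinyl ketone. This replaces the usual Claisen–Schmidt condensation.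
- The aryl iodide comes from regioselective iodination of a diacetylated 3-methoxycatechol that already carries the 1,1-dimethylallyl group. The iodination site is the only activated, unhindered position, ortho to OMe.
- The 1,1-dimethylallyl quaternary carbon is built directly by an aromatic Claisen [3,3] rearrangement of the O-prenyl ether of 3-methoxycatechol. The other ortho position is blocked by OH, so only one site is available.
- The vinyl ketone comes from Stille acylation of 4-acetoxybenzoyl chloride. Both aromatic rings come from commercial materials, so no ring is formed in the route.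

## Route

**Step 1**
Reactants: 1 (3-methoxycatechol), 2 (prenyl bromide)
Product: 3 (2-methoxy-6-[(3-methylbut-2-en-1-yl)oxy]phenol)
Conditions: K2CO3 (1.1 equiv), acetone, 0 °C → rt, slow addition of 2
Reagents that add atoms: prenyl bromide, CC(C)=CCBr (adds the prenyl group)
Why: Williamson mono-O-alkylation occurs at the less hindered, more acidic C1-OH, which is meta to OMe. The C2-OH is buttressed by OMe and the neighbouring OH. No stereocentre is formed.

**Step 2**
Reactants: 3
Product: 4 (3-methoxy-6-(2-methylbut-3-en-2-yl)benzene-1,2-diol)
Conditions: PhNEt2, BHT, Ar, 170 °C (sealed tube), 2 h; cold aqueous KHSO4 workup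
Reagents that add atoms: none
Why: Aromatic Claisen [3,3] rearrangement via a chair transition state inverts the allyl terminus, so O–CH2–CH=CMe2 becomes Ar–CMe2–CH=CH2. It can only go to C6, since C2 carries OH, and the dienone then tautomerises to the phenol. The amine solvent buffers acid, which suppresses cyclisation to the dihydrobenzofuran. The quaternary carbon is created here without any stereocentre.

**Step 3**
Reactants: 4, 5 (acetic anhydride)
Product: 6 (3-methoxy-6-(2-methylbut-3-en-2-yl)-1,2-phenylene diacetate)
Conditions: Ac2O (3 equiv), pyridine, DMAP (cat.), CH2Cl2, 0 °C → rt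
Reagents that add atoms: acetic anhydride, CC(=O)OC(C)=O (adds two acetyl groups)
Why: Acetylation masks the oxidation-prone catechol. Acetates are removable by base, whereas benzyl (needs H2, which would reduce the vinyl group) and MOM or silyl groups (need acid, which cyclises the reverse-prenyl phenol) are not suitable.

**Step 4**
Reactants: 6, 7 (N-iodosuccinimide)
Product: 8 (4-iodo-3-methoxy-6-(2-methylbut-3-en-2-yl)-1,2-phenylene diacetate, numbered as a catechol)
Conditions: NIS (1.05 equiv), TFA (10 mol%), MeCN, 0 °C → rt, dark
Reagents that add atoms: NIS, O=C1CCC(=O)N1I (adds I)
Why: Electrophilic aromatic iodination goes ortho to the strongest donor (OMe) at the position that is not hindered. The only other free position is flanked by the tertiary alkyl group and is meta to OMe.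

**Step 5**
Reactants: 9 (4-acetoxybenzoyl chloride), 10 (tributyl(vinyl)stannane)
Product: 11 (1-(4-acetoxyphenyl)prop-2-en-1-one, i.e. 4-acryloylphenyl acetate)
Conditions: PdCl2(PPh3)2 (3 mol%), BHT, toluene, 80 °C; KF/silica workup
Reagents that add atoms: vinyltributylstannane, C=C[Sn](CCCC)(CCCC)CCCC (adds the vinyl group)
Why: Stille acyl cross-coupling (acid chloride + vinylstannane) gives the aryl vinyl ketone. The aryl acetate is untouched.

**Step 6**
Reactants: 8, 11 (1.5 equiv)
Product: 12 ((E)-chalcone triacetate: 3-methoxy-6-(2-methylbut-3-en-2-yl)-4-[(E)-3-(4-acetoxyphenyl)-3-oxoprop-1-en-1-yl]-1,2-phenylene diacetate)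
Conditions: Pd(OAc)2 (5 mol%), P(o-tol)3 (10 mol%), Et3N, MeCN, 80 °C, BHT
Reagents that add atoms: none
Why: In the Mizoroki–Heck reaction, the electron-poor vinyl ketone inserts much faster than the hindered, unactivated reverse-prenyl alkene. Syn-carbopalladation followed by syn β-H elimination from the anti-periplanar conformer gives the E-enone exclusively. This sets the only stereo-element. The strategy is bolder than the condensation route because the hindered, electron-rich iodide must couple cleanly.

**Step 7**
Reactants: 12
Product: 13 (target: (E)-3-[3,4-dihydroxy-2-methoxy-5-(2-methylbut-3-en-2-yl)phenyl]-1-(4-hydroxyphenyl)prop-2-en-1-one)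
Conditions: K2CO3 (4 equiv), MeOH, Ar, 0 °C → rt, 1 h; then 1 M HCl to pH ≈ 4
Reagents that add atoms: none
Why: Methanolysis of the three phenyl acetates uses base. The E-enone and the terminal vinyl group are unaffected, and the brief acidic quench is too mild to cyclise the reverse prenyl group.

## Compound list
1 | 3-methoxycatechol | COc1cccc(O)c1O | starting material
2 | prenyl bromide | CC(C)=CCBr | starting material
3 | 2-methoxy-6-(prenyloxy)phenol | COc1cccc(OCC=C(C)C)c1O | intermediate
4 | 3-methoxy-6-(2-methylbut-3-en-2-yl)benzene-1,2-diol | COc1ccc(C(C)(C)C=C)c(O)c1O | intermediate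
5 | acetic anhydride | CC(=O)OC(C)=O | starting material (reagent)
6 | catechol diacetate of 4 | COc1ccc(C(C)(C)C=C)c(OC(C)=O)c1OC(C)=O | intermediate
7 | N-iodosuccinimide | O=C1CCC(=O)N1I | starting material (reagent)
8 | aryl iodide diacetate | COc1c(I)cc(C(C)(C)C=C)c(OC(C)=O)c1OC(C)=O | intermediate
9 | 4-acetoxybenzoyl chloride | CC(=O)Oc1ccc(C(=O)Cl)cc1 | starting material
10 | tributyl(vinyl)stannane | C=C[Sn](CCCC)(CCCC)CCCC | starting material
11 | 4-acryloylphenyl acetate | C=CC(=O)c1ccc(OC(C)=O)cc1 | intermediate
12 | chalcone triacetate | COc1c(/C=C/C(=O)c2ccc(OC(C)=O)cc2)cc(C(C)(C)C=C)c(OC(C)=O)c1OC(C)=O | intermediate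
13 | target, IN0234 | C=CC(C)(C)c1cc(/C=C/C(=O)c2ccc(O)cc2)c(OC)c(O)c1O | target

## Totals
- Total steps: 7.
- Longest linear sequence: 6 (1 → 3 → 4 → 6 → 8 → 12 → 13).

## Three steps most likely to fail
1. **Step 2 (Claisen).** The reverse-prenyl phenol can cyclise to a 2,3,3-trimethyldihydrobenzofuran or undergo Cope-type isomerisation at 170 °C.
   - Fallback (different approach): brominate ortho to the free OH and install the group by Pd-catalysed γ-selective Suzuki coupling of the aryl bromide with prenyl-Bpin, which forms the quaternary carbon under neutral conditions.
2. **Step 1 (mono-prenylation regioselectivity).** The assumed C1-OH selectivity could give a mixture with the C2 ether or the bis-ether.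
   - Fallback (different approach): start from 2,3-dimethoxyphenol, where O-prenylation is unambiguous. Do the Claisen, then selective BCl3 demethylation of the OMe ortho to the OH. This fixes the regiochemistry by substrate design.
3. **Step 6 (Heck).** The vinyl ketone may polymerise, or the hindered iodide may couple poorly.
   - Fallback (different approach): convert iodide 8 to the aldehyde by Pd-catalysed formylation, then build the enone by base-mediated condensation with 4-hydroxyacetophenone, which is the classical disconnection.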